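## Retrosynthetic overview

1. Last disconnection: the E-styrenyl tertiary alcohol, by a Heck coupling of a 5'-iodoflavanone with 2-methylbut-3-en-2-ol.
2. Key disconnection: the 3'-prenyl C–C bond, by an aromatic Claisen ([3,3]-sigmatropic) rearrangement of the 4'-O-(1,1-dimethylallyl) ether of a 3'-iodo-4'-hydroxyflavanone. The iodine blocks one ortho carbon and later serves as the Heck handle.
3. The ether comes from palladium-catalysed O-tert-allylation of the iodophenol, which comes from 7-O-silylated (2S)-liquiritigenin by ortho-iodination.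
4. No ring is formed: rings A, C and B and the C2 (S) centre are bought intact in natural (2S)-liquiritigenin. Strong base is avoided throughout so the flavanone never opens to the chalcone.

Assumption: (2S)-liquiritigenin is bought as the natural, enantiopure licorice flavanone; its ee is checked by chiral HPLC on receipt and again after steps 5 and 8.

## Route

Step 1
Reactants: 1 (2S)-liquiritigenin [(2S)-7-hydroxy-2-(4-hydroxyphenyl)chroman-4-one]
Product: 2 (2S)-2-(4-hydroxyphenyl)-7-(triisopropylsilyloxy)chroman-4-one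
Conditions: TIPSCl (1.05 equiv), imidazole (2.2 equiv), DMF, 0 °C to rt
Reagents that add atoms: triisopropylsilyl chloride (TIPSCl), CC(C)[Si](Cl)(C(C)C)C(C)C
Why: Chemoselective phenol silylation: the 7-OH is a vinylogous acid (para to the C4 carbonyl, 2–3 pKa units more acidic than the 4'-OH), so with a weak base only it is ionised and silylated, and imidazole is too weak to open the chromanone, so C2 stays S.

Step 2
Reactants: 2 (2S)-2-(4-hydroxyphenyl)-7-(triisopropylsilyloxy)chroman-4-one
Product: 3 (2S)-2-(4-hydroxy-3-iodophenyl)-7-(triisopropylsilyloxy)chroman-4-one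
Conditions: NIS (1.0 equiv), TFA (0.2 equiv), MeCN, 0 °C, dark
Reagents that add atoms: N-iodosuccinimide (NIS), O=C1CCC(=O)N1I
Why: Electrophilic aromatic iodination goes ortho to the only free phenol (para position blocked) on ring B, while ring A is deactivated by the C4 carbonyl and shielded by the bulky silyl ether, and one equivalent of NIS stops at the mono-iodide because the first iodine deactivates the ring.

Step 3
Reactants: 4 2-methylbut-3-en-2-ol
Product: 6 tert-butyl 2-methylbut-3-en-2-yl carbonate, via lithium 2-methylbut-3-en-2-olate 5 (not isolated)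
Conditions: n-BuLi (1.0 equiv), THF, −78 to 0 °C; then Boc2O, 0 °C to rt
Reagents that add atoms: di-tert-butyl dicarbonate (Boc2O), CC(C)(C)OC(=O)OC(=O)OC(C)(C)C; n-butyllithium, [Li]CCCC (supplies only the lithium of 5)
Why: O-acylation of the pre-formed lithium tert-alkoxide with Boc2O gives the mixed carbonate without ionising the tertiary allylic C–O bond.

Step 4
Reactants: 3 (2S)-2-(4-hydroxy-3-iodophenyl)-7-(triisopropylsilyloxy)chroman-4-one, 6 tert-butyl 2-methylbut-3-en-2-yl carbonate
Product: 7 (2S)-2-[3-iodo-4-(2-methylbut-3-en-2-yloxy)phenyl]-7-(triisopropylsilyloxy)chroman-4-one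
Conditions: Pd(PPh3)4 (3 mol%), 6 (2 equiv), THF, 4 Å MS, 0 °C; filtration through a short pad of Et3N-washed silica
Reagents that add atoms: none
Why: Tsuji–Trost O-allylation: zerovalent palladium ionises 6 with loss of CO2, the tert-butoxide formed deprotonates the phenol, and the phenoxide attacks the 1,1-dimethyl-π-allyl palladium cation at its more substituted end under kinetic control to give the tertiary ether, this ionisation at 0 °C being much faster than oxidative addition into the electron-rich aryl iodide.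

Step 5
Reactants: 7 (2S)-2-[3-iodo-4-(2-methylbut-3-en-2-yloxy)phenyl]-7-(triisopropylsilyloxy)chroman-4-one
Product: 9 (2S)-2-[4-hydroxy-3-iodo-5-(3-methylbut-2-en-1-yl)phenyl]-7-(triisopropylsilyloxy)chroman-4-one, via ortho-dienone 8 (not isolated)
Conditions: PhMe (degassed, base-washed glassware), 110 °C, sealed tube
Reagents that add atoms: none
Why: Aromatic Claisen rearrangement ([3,3]-sigmatropic shift) through a chair transition state transfers the allyl unit with inversion of its ends (the tertiary ether becomes a linear prenyl group) to the only free ortho carbon, the iodine blocking the other, and tautomerisation of dienone 8 restores the phenol, the neutral medium leaving C2 untouched.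

Step 6
Reactants: 9 (2S)-2-[4-hydroxy-3-iodo-5-(3-methylbut-2-en-1-yl)phenyl]-7-(triisopropylsilyloxy)chroman-4-one
Product: 10 (2S)-2-[3-iodo-4-methoxy-5-(3-methylbut-2-en-1-yl)phenyl]-7-(triisopropylsilyloxy)chroman-4-one
Conditions: MeOH (3 equiv), PPh3 (1.5 equiv), DIAD (1.5 equiv), THF, 0 °C to rt
Reagents that add atoms: methanol, CO
Why: Mitsunobu etherification under neutral conditions methylates the hindered but fairly acidic ortho-iodophenol through the small methoxyphosphonium electrophile, avoiding the carbonate bases that would open the flavanone ring through the 4'-phenoxide.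

Step 7
Reactants: 10 (2S)-2-[3-iodo-4-methoxy-5-(3-methylbut-2-en-1-yl)phenyl]-7-(triisopropylsilyloxy)chroman-4-one
Product: 11 (2S)-7-hydroxy-2-[3-iodo-4-methoxy-5-(3-methylbut-2-en-1-yl)phenyl]chroman-4-one
Conditions: TBAF (1.1 equiv), AcOH (1.2 equiv), THF, 0 °C
Reagents that add atoms: none
Why: Fluoride-driven desilylation is fast for the electron-poor 7-aryloxysilane, and the acetic acid buffer keeps the medium near neutral, so the flavanone, the prenyl group and the aryl iodide are unaffected.

Step 8
Reactants: 11 (2S)-7-hydroxy-2-[3-iodo-4-methoxy-5-(3-methylbut-2-en-1-yl)phenyl]chroman-4-one, 4 2-methylbut-3-en-2-ol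
Product: 12 (2S)-7-hydroxy-2-{3-[(1E)-3-hydroxy-3-methylbut-1-en-1-yl]-4-methoxy-5-(3-methylbut-2-en-1-yl)phenyl}chroman-4-one
Conditions: Pd(OAc)2 (5 mol%), n-Bu4NCl (1 equiv), NaHCO3 (2.5 equiv), 4 (3 equiv), DMF, 70 °C
Reagents that add atoms: none
Why: Heck reaction under phosphine-free Jeffery conditions: the aryl palladium iodide adds to the terminal carbon of the monosubstituted alkene and β-hydride elimination, possible only toward the ring because the carbinol carbon bears no hydrogen, gives the E-styrene, while the 7-phenoxide formed by the mild base disfavours enolisation and ring opening, so C2 remains S.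

## Compound list

1 | (2S)-liquiritigenin, (2S)-7-hydroxy-2-(4-hydroxyphenyl)chroman-4-one | Oc1ccc([C@@H]2CC(=O)c3ccc(O)cc3O2)cc1 | starting material
2 | (2S)-2-(4-hydroxyphenyl)-7-(triisopropylsilyloxy)chroman-4-one | Oc1ccc([C@@H]2CC(=O)c3ccc(O[Si](C(C)C)(C(C)C)C(C)C)cc3O2)cc1 | intermediate
3 | (2S)-2-(4-hydroxy-3-iodophenyl)-7-(triisopropylsilyloxy)chroman-4-one | Oc1ccc([C@@H]2CC(=O)c3ccc(O[Si](C(C)C)(C(C)C)C(C)C)cc3O2)cc1I | intermediate
4 | 2-methylbut-3-en-2-ol | C=CC(C)(C)O | starting material
5 | lithium 2-methylbut-3-en-2-olate | C=CC(C)(C)[O-].[Li+] | intermediate (not isolated)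
6 | tert-butyl 2-methylbut-3-en-2-yl carbonate | C=CC(C)(C)OC(=O)OC(C)(C)C | intermediate
7 | (2S)-2-[3-iodo-4-(2-methylbut-3-en-2-yloxy)phenyl]-7-(triisopropylsilyloxy)chroman-4-one | C=CC(C)(C)Oc1ccc([C@@H]2CC(=O)c3ccc(O[Si](C(C)C)(C(C)C)C(C)C)cc3O2)cc1I | intermediate
8 | ortho-dienone, (2S)-2-[5-iodo-3-(3-methylbut-2-en-1-yl)-4-oxocyclohexa-1,5-dien-1-yl]-7-(triisopropylsilyloxy)chroman-4-one (new sp3 ring carbon unassigned, transient) | O=C1C(I)=CC([C@@H]2CC(=O)c3ccc(O[Si](C(C)C)(C(C)C)C(C)C)cc3O2)=CC1CC=C(C)C | intermediate (not isolated)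
9 | (2S)-2-[4-hydroxy-3-iodo-5-(3-methylbut-2-en-1-yl)phenyl]-7-(triisopropylsilyloxy)chroman-4-one | CC(C)=CCc1cc([C@@H]2CC(=O)c3ccc(O[Si](C(C)C)(C(C)C)C(C)C)cc3O2)cc(I)c1O | intermediate
10 | (2S)-2-[3-iodo-4-methoxy-5-(3-methylbut-2-en-1-yl)phenyl]-7-(triisopropylsilyloxy)chroman-4-one | COc1c(I)cc([C@@H]2CC(=O)c3ccc(O[Si](C(C)C)(C(C)C)C(C)C)cc3O2)cc1CC=C(C)C | intermediate
11 | (2S)-7-hydroxy-2-[3-iodo-4-methoxy-5-(3-methylbut-2-en-1-yl)phenyl]chroman-4-one | COc1c(I)cc([C@@H]2CC(=O)c3ccc(O)cc3O2)cc1CC=C(C)C | intermediate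
12 | (2S)-7-hydroxy-2-{3-[(1E)-3-hydroxy-3-methylbut-1-en-1-yl]-4-methoxy-5-(3-methylbut-2-en-1-yl)phenyl}chroman-4-one | COc1c(/C=C/C(C)(C)O)cc([C@@H]2CC(=O)c3ccc(O)cc3O2)cc1CC=C(C)C | target

## Step count and risks

Total steps: 8. Longest linear sequence: 7 (steps 1, 2, 4, 5, 6, 7, 8); step 3 is a one-step side branch that prepares the allylating reagent.

The three steps most likely to fail:

Step 4 (palladium etherification next to an aryl iodide; risk of C–I insertion or of the linear prenyl ether). The fallback sets out from 3 and comes back at 7, replacing the π-allyl chemistry by a propargyl electrophile. Compound 3 is treated with 3-chloro-3-methylbut-1-yne, CuCl2·2H2O (1 mol%) and DBU in MeCN at 0 °C to give the tertiary propargyl ether (2S)-2-[3-iodo-4-(2-methylbut-3-yn-2-yloxy)phenyl]-7-(triisopropylsilyloxy)chroman-4-one F1. Semihydrogenation of the alkyne (H2 1 atm, Pd on CaCO3 poisoned with Pb(OAc)2, quinoline, EtOAc, rt, stopped at one equivalent) then gives 7.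

Step 5 (Claisen rearrangement; risk of fragmentation of the tertiary ether to 3 and isoprene, or erosion of C2 at 110 °C). The fallback sets out from 2 and comes back at 10, giving up the rearrangement and attaching the prenyl group by cross-coupling. Compound 2 with NIS (2.1 equiv) and catalytic TFA gives the symmetric diiodophenol (2S)-2-(4-hydroxy-3,5-diiodophenyl)-7-(triisopropylsilyloxy)chroman-4-one F2. Mitsunobu methylation as in step 6 gives (2S)-2-(3,5-diiodo-4-methoxyphenyl)-7-(triisopropylsilyloxy)chroman-4-one F3. A mono-Stille coupling with tributyl(3-methylbut-2-en-1-yl)stannane (0.9 equiv, Pd(PPh3)4, PhMe, 90 °C) then gives 10; the two iodines are equivalent, and unreacted F3 is recycled.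

Step 8 (last-step Heck on the unprotected flavanone; risk of palladium hydride migration of the prenyl double bond or sluggish coupling). The fallback sets out from 11 and comes back at 12, replacing the Heck reaction by a Suzuki–Miyaura coupling in which the E geometry is fixed beforehand. Copper-catalysed protoboration of 2-methylbut-3-yn-2-ol (B2pin2, CuCl, NaOt-Bu, xantphos, MeOH, THF, rt) gives (E)-2-methyl-4-(4,4,5,5-tetramethyl-1,3,2-dioxaborolan-2-yl)but-3-en-2-ol F4. F4 is coupled with 11 (PdCl2(dppf), K3PO4, dioxane/H2O, 50 °C) to give 12.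

## Further compounds

F1 | step 4 | (2S)-2-[3-iodo-4-(2-methylbut-3-yn-2-yloxy)phenyl]-7-(triisopropylsilyloxy)chroman-4-one | C#CC(C)(C)Oc1ccc([C@@H]2CC(=O)c3ccc(O[Si](C(C)C)(C(C)C)C(C)C)cc3O2)cc1I
F2 | step 5 | (2S)-2-(4-hydroxy-3,5-diiodophenyl)-7-(triisopropylsilyloxy)chroman-4-one | Oc1c(I)cc([C@@H]2CC(=O)c3ccc(O[Si](C(C)C)(C(C)C)C(C)C)cc3O2)cc1I
F3 | step 5 | (2S)-2-(3,5-diiodo-4-methoxyphenyl)-7-(triisopropylsilyloxy)chroman-4-one | COc1c(I)cc([C@@H]2CC(=O)c3ccc(O[Si](C(C)C)(C(C)C)C(C)C)cc3O2)cc1I
F4 | step 8 | (E)-2-methyl-4-(4,4,5,5-tetramethyl-1,3,2-dioxaborolan-2-yl)but-3-en-2-ol | CC(C)(O)/C=C/B1OC(C)(C)C(C)(C)O1
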